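**Retrosynthetic overview**

- The (1Z,3E)-dienol is made last, by Z-selective semi-reduction of an (E)-enyne; the enyne comes from Sonogashira coupling of a C2-ethynyl macrocycle with (R,E)-1-iodopent-1-en-3-ol.
- The N9 acetyl group comes from selective acetylation of the unhindered ring amine of the ethynyl triazalactam.
- The thirteen-membered ring comes from a transamidative ring expansion 4 → 9 → 13 of an N-(4-bromobutyl)-4-alkynyl β-lactam, triggered by propane-1,3-diamine.
- The C2 stereocentre comes from an enantioconvergent copper-catalysed alkynylation of racemic 4-acetoxyazetidin-2-one (from vinyl acetate and chlorosulfonyl isocyanate) with ethynyltrimethylsilane.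
- Ring order: azetidinone first, then the nine-membered lactam, then the thirteen-membered lactam (the last two in one flask).

Assumption: the chiral propargylic alcohol of step 6 is bought as its single (R) enantiomer; the PyBox antipode in step 2 is defined as the one that delivers the R lactam.

**Route**

Step 1
Reactants: 1 vinyl acetate; 2 chlorosulfonyl isocyanate
Product: 4 rac-4-acetoxyazetidin-2-one, via N-chlorosulfonyl lactam 3 (not isolated)
Conditions: neat 1 (excess), 5–10 °C; then aq NaHCO3, Na2SO3, 0 °C
Reagents that add atoms: none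
Why: Stepwise [2+2] cycloaddition of the isocyanate to the enol ester (nitrogen ends on the acetoxy-bearing carbon via the stabilised zwitterion), then reductive hydrolysis of the N–SO2Cl group; the racemic centre is harmless because step 2 erases it.

Step 2
Reactants: 4 rac-4-acetoxyazetidin-2-one; 5 ethynyltrimethylsilane
Product: 7 (R)-4-[(trimethylsilyl)ethynyl]azetidin-2-one, via azetinone 6 (not isolated)
Conditions: Cu(MeCN)4PF6 (5 mol%), Ph-PyBox (6 mol%, antipode giving (R)-7), i-Pr2NEt (2 equiv), 5 (1.5 equiv), CH2Cl2, −20 °C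
Reagents that add atoms: none
Why: Proposed new method: i-Pr2NEt removes AcOH from either enantiomer of 4 (N–H deprotonation, then loss of acetate) to give the flat N-acyl imine 6, so the racemate converges; the PyBox-bound monovalent-copper acetylide of 5 binds the imine nitrogen and transfers the alkynyl group to one face of the C=N carbon, which sets the R centre, and the copper amidate is protonated by the next alkyne to close the cycle (ee can be raised by recrystallisation); the closest known reaction type is the copper/PyBox-catalysed enantioselective alkynylation of N-acyl imines and iminium ions generated in situ, and the racemic displacement of the acetate of 4 by metal acetylides runs through the same azetinone.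

Step 3
Reactants: 7 (R)-4-[(trimethylsilyl)ethynyl]azetidin-2-one; 8 1,4-dibromobutane
Product: 10 (R)-1-(4-bromobutyl)-4-[(trimethylsilyl)ethynyl]azetidin-2-one, via sodium lactamate 9 (not isolated)
Conditions: NaH (1.0 equiv), DMF, 0 °C; then 8 (4 equiv), 0 → 25 °C
Reagents that add atoms: none
Why: SN2 N-alkylation of the lactam anion; the excess of dibromide suppresses double alkylation and exactly one equivalent of base leaves the propargylic C–H untouched, so the stereocentre is retained.

Step 4
Reactants: 10 (R)-1-(4-bromobutyl)-4-[(trimethylsilyl)ethynyl]azetidin-2-one; 11 propane-1,3-diamine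
Product: 15 (R)-2-ethynyl-1,5,9-triazacyclotridecan-4-one, via aminated lactam 12 (not isolated), via nine-membered lactam 13 (not isolated), via silylated macrocycle 14 (not isolated)
Conditions: 11 (5 equiv), K2CO3 (2 equiv), MeCN, 25 °C; excess 11 evaporated; i-PrOH (0.02 M), 80 °C; then MeOH, 25 °C
Reagents that add atoms: none
Why: Amination followed by transamidative ring expansion: SN2 by one NH2 gives 12, its secondary amine opens the strained β-lactam through a seven-membered transition state (4 → 9, β-lactam transamidation), and the pendant NH2 of 13 then attacks the medium-ring tertiary lactam through a six-membered tetrahedral intermediate (zip reaction, 9 → 13), driven by relief of nine-ring strain and formation of a secondary amide; no bond to the stereocentre is touched, and K2CO3/MeOH finally removes the silyl group.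

Step 5
Reactants: 15 (R)-2-ethynyl-1,5,9-triazacyclotridecan-4-one
Product: 16 (R)-9-acetyl-2-ethynyl-1,5,9-triazacyclotridecan-4-one
Conditions: Ac2O (1.0 equiv), Et3N (1.2 equiv), CH2Cl2, −78 → −20 °C
Reagents that add atoms: acetic anhydride, CC(=O)OC(C)=O
Why: Chemoselective N-acylation: N9 is an unhindered dialkylamine, whereas N1 is α-branched and much less basic (propargylic and β-carbonyl substituents) and the amide N–H is inert, so one equivalent of anhydride at low temperature acetylates N9 only.

Step 6
Reactants: 17 (R)-pent-1-yn-3-ol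
Product: 19 (R,E)-1-iodopent-1-en-3-ol, via alkenylzirconocene 18 (not isolated)
Conditions: Cp2Zr(H)Cl (2.2 equiv), THF, 0 → 25 °C; then I2 (1.1 equiv), 0 °C
Reagents that add atoms: iodine, II
Why: Hydrozirconation–iodination: the first equivalent of Cp2Zr(H)Cl caps the hydroxyl as a zirconium alkoxide, the second adds syn with zirconium on the terminal carbon, and iodinolysis with retention gives the E iodide without touching the carbinol centre.

Step 7
Reactants: 16 (R)-9-acetyl-2-ethynyl-1,5,9-triazacyclotridecan-4-one; 19 (R,E)-1-iodopent-1-en-3-ol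
Product: 20 (R)-9-acetyl-2-[(3E,5R)-5-hydroxyhept-3-en-1-yn-1-yl]-1,5,9-triazacyclotridecan-4-one
Conditions: Pd(PPh3)4 (5 mol%), CuI (10 mol%), Et2NH (5 equiv), degassed THF, 25 °C
Reagents that add atoms: none
Why: Sonogashira coupling (zerovalent palladium oxidative addition, copper acetylide transmetalation) joins the terminal alkyne to the alkenyl iodide with retention of the E geometry; the free amine, amides and alcohol are tolerated.

Step 8
Reactants: 20 (R)-9-acetyl-2-[(3E,5R)-5-hydroxyhept-3-en-1-yn-1-yl]-1,5,9-triazacyclotridecan-4-one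
Product: 21 (2R)-9-acetyl-2-[(1Z,3E,5R)-5-hydroxyhepta-1,3-dien-1-yl]-1,5,9-triazacyclotridecan-4-one
Conditions: Zn dust activated with Cu(OAc)2 and AgNO3, MeOH–H2O (1:1), 40 °C
Reagents that add atoms: none
Why: Boland-type syn semi-reduction: activated zinc reduces only the conjugated alkyne to the Z alkene and leaves the E alkene, the allylic C–O and C–N bonds and both stereocentres untouched.

**Compound list**

1 | vinyl acetate | CC(=O)OC=C | starting material
2 | chlorosulfonyl isocyanate | O=C=NS(=O)(=O)Cl | starting material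
3 | rac-1-(chlorosulfonyl)-4-oxoazetidin-2-yl acetate | CC(=O)OC1CC(=O)N1S(=O)(=O)Cl | intermediate
4 | rac-4-acetoxyazetidin-2-one (4-oxoazetidin-2-yl acetate) | CC(=O)OC1CC(=O)N1 | intermediate
5 | ethynyltrimethylsilane | C#C[Si](C)(C)C | starting material
6 | azet-2(3H)-one (1-azetin-4-one) | O=C1CC=N1 | intermediate
7 | (R)-4-[(trimethylsilyl)ethynyl]azetidin-2-one | O=C1C[C@H](C#C[Si](C)(C)C)N1 | intermediate
8 | 1,4-dibromobutane | BrCCCCBr | starting material
9 | sodium salt of (R)-4-[(trimethylsilyl)ethynyl]azetidin-2-one | O=C1C[C@H](C#C[Si](C)(C)C)[N-]1.[Na+] | intermediate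
10 | (R)-1-(4-bromobutyl)-4-[(trimethylsilyl)ethynyl]azetidin-2-one | O=C1C[C@H](C#C[Si](C)(C)C)N1CCCCBr | intermediate
11 | propane-1,3-diamine | NCCCN | starting material
12 | (R)-1-{4-[(3-aminopropyl)amino]butyl}-4-[(trimethylsilyl)ethynyl]azetidin-2-one | O=C1C[C@H](C#C[Si](C)(C)C)N1CCCCNCCCN | intermediate
13 | (R)-1-(3-aminopropyl)-4-[(trimethylsilyl)ethynyl]-1,5-diazonan-2-one | O=C1C[C@H](C#C[Si](C)(C)C)NCCCCN1CCCN | intermediate
14 | (R)-2-[(trimethylsilyl)ethynyl]-1,5,9-triazacyclotridecan-4-one | O=C1C[C@H](C#C[Si](C)(C)C)NCCCCNCCCN1 | intermediate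
15 | (R)-2-ethynyl-1,5,9-triazacyclotridecan-4-one | O=C1C[C@H](C#C)NCCCCNCCCN1 | intermediate
16 | (R)-9-acetyl-2-ethynyl-1,5,9-triazacyclotridecan-4-one | O=C1C[C@H](C#C)NCCCCN(C(C)=O)CCCN1 | intermediate
17 | (R)-pent-1-yn-3-ol | C#C[C@H](O)CC | starting material
18 | (R,E)-1-[chlorobis(cyclopentadienyl)zirconio]pent-1-en-3-ol, O-bound to a second Cp2Zr(Cl) unit | CC[C@@H](O[Zr](Cl)(C1C=CC=C1)C1C=CC=C1)/C=C/[Zr](Cl)(C1C=CC=C1)C1C=CC=C1 | intermediate
19 | (R,E)-1-iodopent-1-en-3-ol | CC[C@@H](O)/C=C/I | intermediate
20 | (R)-9-acetyl-2-[(3E,5R)-5-hydroxyhept-3-en-1-yn-1-yl]-1,5,9-triazacyclotridecan-4-one | O=C1C[C@H](C#C/C=C/[C@H](O)CC)NCCCCN(C(C)=O)CCCN1 | intermediate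
21 | (2R)-9-acetyl-2-[(1Z,3E,5R)-5-hydroxyhepta-1,3-dien-1-yl]-1,5,9-triazacyclotridecan-4-one (CNP0251539.1) | CC[C@@H](O)/C=C/C=C\[C@H]1CC(=O)NCCCN(C(C)=O)CCCCN1 | target

**Step count and risks**

Total steps: 8. Longest linear sequence: 7 (steps 1, 2, 3, 4, 5, 7, 8; step 6 is a one-step side branch).

The three steps most likely to fail:

Step 2 (the proposed new alkynylation). Azetinone formation may be slow, the small imine may give modest ee, or the product lactam may inhibit copper. The fallback uses known sulfinimine chemistry, sets out from 5 and returns at 7. Compound 5 is lithiated (n-BuLi, THF, −78 °C) and formylated with DMF to give 3-(trimethylsilyl)prop-2-ynal F1. Condensation with (S)-tert-butanesulfinamide (Ti(OEt)4, THF) gives (S,E)-2-methyl-N-[3-(trimethylsilyl)prop-2-yn-1-ylidene]propane-2-sulfinamide F2. Addition of the titanium enolate of methyl acetate (LiN(i-Pr)2, ClTi(OiPr)3, THF, −78 °C) through a closed six-membered transition state gives methyl (R)-3-{[(S)-tert-butylsulfinyl]amino}-5-(trimethylsilyl)pent-4-ynoate F3. HCl in MeOH removes the auxiliary to give methyl (R)-3-amino-5-(trimethylsilyl)pent-4-ynoate F4, and t-BuMgCl (THF, 0 °C) closes the β-lactam to 7.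

Step 4 (the ring-expansion cascade). It may stall at 12 or 13, or the β-lactam may be opened intermolecularly by the diamine. The fallback replaces ring expansion by templated macrolactamization, sets out from 10 and returns at 14. Compound 10 is aminated with 11 (K2CO3, MeCN, 25 °C) and the crude product is methanolysed at the β-lactam (HCl, MeOH, 60 °C) to the open-chain methyl (R)-3-({4-[(3-aminopropyl)amino]butyl}amino)-5-(trimethylsilyl)pent-4-ynoate F5. Boron-templated lactamization (B(NMe2)3, xylene, reflux, 5 mM) gathers the three nitrogens on boron and closes the thirteen-membered lactam at the primary amine to give 14, which is desilylated (K2CO3, MeOH) to 15 as in step 4.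

Step 8 (the late semi-reduction). Conversion may be incomplete on the polar amino substrate, or over-reduction and Z to E drift may occur. The fallback builds the Z alkene before the diene is joined, sets out from 16 and 17 and returns at 21. Compound 16 is iodinated at the alkyne terminus (I2, morpholine, toluene, 25 °C) to (R)-9-acetyl-2-(iodoethynyl)-1,5,9-triazacyclotridecan-4-one F6. Diimide reduction (2-nitrobenzenesulfonyl hydrazide, Et3N, THF/i-PrOH, 25 °C) gives (R)-9-acetyl-2-[(Z)-2-iodoethenyl]-1,5,9-triazacyclotridecan-4-one F7. Separately, 17 is hydroborated with pinacolborane (Cp2Zr(H)Cl 10 mol%, Et3N, 60 °C) to (R,E)-1-(4,4,5,5-tetramethyl-1,3,2-dioxaborolan-2-yl)pent-1-en-3-ol F8. Suzuki–Miyaura coupling of F7 with F8 (Pd(PPh3)4, aq K3PO4, THF, 40 °C) proceeds with retention at both alkenes and gives 21 directly.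

**Further compounds**

F1 | step 2 | 3-(trimethylsilyl)prop-2-ynal | C[Si](C)(C)C#CC=O
F2 | step 2 | (S,E)-2-methyl-N-[3-(trimethylsilyl)prop-2-yn-1-ylidene]propane-2-sulfinamide | CC(C)(C)[S@](=O)/N=C/C#C[Si](C)(C)C
F3 | step 2 | methyl (R)-3-{[(S)-tert-butylsulfinyl]amino}-5-(trimethylsilyl)pent-4-ynoate | COC(=O)C[C@H](C#C[Si](C)(C)C)N[S@@](=O)C(C)(C)C
F4 | step 2 | methyl (R)-3-amino-5-(trimethylsilyl)pent-4-ynoate | COC(=O)C[C@H](C#C[Si](C)(C)C)N
F5 | step 4 | methyl (R)-3-({4-[(3-aminopropyl)amino]butyl}amino)-5-(trimethylsilyl)pent-4-ynoate | COC(=O)C[C@H](C#C[Si](C)(C)C)NCCCCNCCCN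
F6 | step 8 | (R)-9-acetyl-2-(iodoethynyl)-1,5,9-triazacyclotridecan-4-one | O=C1C[C@H](C#CI)NCCCCN(C(C)=O)CCCN1
F7 | step 8 | (R)-9-acetyl-2-[(Z)-2-iodoethenyl]-1,5,9-triazacyclotridecan-4-one | O=C1C[C@H](/C=C\I)NCCCCN(C(C)=O)CCCN1
F8 | step 8 | (R,E)-1-(4,4,5,5-tetramethyl-1,3,2-dioxaborolan-2-yl)pent-1-en-3-ol | CC[C@@H](O)/C=C/B1OC(C)(C)C(C)(C)O1
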